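The key step exploits the fact that C6 and C8, the only ring A carbons that carry hydrogen in luteolin, bear methoxy groups in sideritiflavone and each lie between oxygen-bearing carbons (C5 and C7 around C6; C7 and C8a, bonded to O1, around C8). The route rests on cutting both of these C–O bonds and making them together, late, on the intact flavone by copper-mediated exchange of two bromides for methoxide. The coupling substrate is luteolin with its ring B catechol locked as a diphenylmethylene ketal, O5 and O7 methylated, and bromine at C6 and C8. A single Lewis-acid treatment then frees the catechol and the chelated 5-hydroxyl.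

Key step: step 4

Remark: the target has no stereocentre and no stereogenic axis, so no step needs stereocontrol.

Step 1
Reactants: 1 luteolin; 2 dichlorodiphenylmethane
Product: 3 2-(2,2-diphenyl-1,3-benzodioxol-5-yl)-5,7-dihydroxy-4H-chromen-4-one (luteolin 3',4'-O-diphenylmethylene ketal)
Conditions: Ph2CCl2 (1.5 equiv), Ph2O, 175 °C, 30 min
Reagents that add atoms: dichlorodiphenylmethane, ClC(Cl)(c1ccccc1)c1ccccc1
Why: Ketal formation between a catechol and a gem-dichloride (double substitution through the chlorodiphenylmethyl cation) should take only the 3',4'-diol of ring B, since it alone can close a five-membered 1,3-benzodioxole, while an open chlorodiphenylmethyl ether at the 7-hydroxyl or the hydrogen-bonded 5-hydroxyl would revert to the phenol on aqueous work-up.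

Step 2
Reactants: 3 2-(2,2-diphenyl-1,3-benzodioxol-5-yl)-5,7-dihydroxy-4H-chromen-4-one; 4 dimethyl sulfate
Product: 5 2-(2,2-diphenyl-1,3-benzodioxol-5-yl)-5,7-dimethoxy-4H-chromen-4-one
Conditions: Me2SO4 (4 equiv), K2CO3 (6 equiv), acetone, reflux, 24 h; then aq. NH3
Reagents that add atoms: dimethyl sulfate, COS(=O)(=O)OC
Why: Williamson-type O-methylation of phenoxides with a hard methylating agent should convert both ring A hydroxyls, the hydrogen-bonded 5-OH being the slow one and the reason for excess reagent and prolonged reflux, while the ketal is stable to base and ammonia destroys the remaining dimethyl sulfate.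

Step 3
Reactants: 5 2-(2,2-diphenyl-1,3-benzodioxol-5-yl)-5,7-dimethoxy-4H-chromen-4-one; 6 N-bromosuccinimide
Product: 7 6,8-dibromo-2-(2,2-diphenyl-1,3-benzodioxol-5-yl)-5,7-dimethoxy-4H-chromen-4-one
Conditions: NBS (2.2 equiv), DMF, 0 °C to rt, dark
Reagents that add atoms: N-bromosuccinimide, O=C1CCC(=O)N1Br
Why: Electrophilic aromatic bromination (SEAr) should go to C6 and C8, the only C–H positions of ring A, because each is ortho or para to all three ring A oxygens (C6: ortho to the 5- and 7-methoxy groups, para to O1; C8: ortho to the 7-methoxy group and O1, para to the 5-methoxy group), whereas ring B and C3 belong to the electron-poor 2-aryl-enone and react far more slowly.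

Step 4
Reactants: 7 6,8-dibromo-2-(2,2-diphenyl-1,3-benzodioxol-5-yl)-5,7-dimethoxy-4H-chromen-4-one; 8 sodium methoxide
Product: 9 2-(2,2-diphenyl-1,3-benzodioxol-5-yl)-5,6,7,8-tetramethoxy-4H-chromen-4-one
Conditions: NaOMe (12 equiv, 25 wt% in MeOH), CuBr (1 equiv), dry DMF, 110 °C, Ar; then aq. NH4Cl
Reagents that add atoms: sodium methoxide, C[O-].[Na+]
Why: CuBr and NaOMe form CuOMe, which most plausibly adds oxidatively into an aryl C–Br bond to give a trivalent copper aryl methoxide that reductively eliminates the aryl methyl ether and returns monovalent copper as CuBr; the sequence runs once at C6 and once at C8. The closest known reaction is the Ullmann-type ether synthesis with NaOMe and a copper halide in DMF, established for twofold exchange on ortho,ortho-disubstituted bromoarenes such as 3,5-dibromo-4-hydroxybenzaldehyde (to syringaldehyde) and for brominated 5,7-dioxygenated flavones. No ring is closed and no stereocentre is formed, so only the C6–O and C8–O bonds are new. Site selectivity is not asked of the coupling itself, because bromine occupies exactly the two former C–H carbons of ring A, and the ether oxygens on C5 and C7 and the ring oxygen O1 next to them can guide copper to each C–Br bond. What the step does need is chemoselectivity for substitution over hydrodebromination and over conjugate attack of methoxide at C2 with opening of ring C; a dry, oxygen-free medium, a full equivalent of CuBr to keep the coupling fast, and the donation of the three ring A oxygens into the C4 carbonyl, which lowers the electrophilicity of the pyranone, are relied on for this. The ketal and the methyl ethers are inert to methoxide.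

Step 5
Reactants: 9 2-(2,2-diphenyl-1,3-benzodioxol-5-yl)-5,6,7,8-tetramethoxy-4H-chromen-4-one; 10 boron trichloride
Product: 12 sideritiflavone (2-(3,4-dihydroxyphenyl)-5-hydroxy-6,7,8-trimethoxy-4H-chromen-4-one), via dichloroboryl chelate 11 (not isolated)
Conditions: BCl3 (4 equiv, 1 M in CH2Cl2), CH2Cl2, −78 to 0 °C; then 1 M aq. HCl, THF, rt
Reagents that add atoms: none
Why: Lewis-acid ether cleavage: BCl3 held between the C4 carbonyl oxygen and O5 in a six-membered chelate should lose chloromethane from that methyl ether only (the standard selective 5-O-demethylation of polymethoxyflavones), the same reagent should open the diphenylmethylene ketal through its diarylmethyl cation as it opens methylenedioxy groups, and hydrolysis of the B–O bonds of 11 during work-up releases the three phenols, the 6-, 7- and 8-methoxy groups having no chelating carbonyl beside them.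

Compound list
1 | luteolin, 2-(3,4-dihydroxyphenyl)-5,7-dihydroxy-4H-chromen-4-one | O=c1cc(-c2ccc(O)c(O)c2)oc2cc(O)cc(O)c12 | starting material
2 | dichlorodiphenylmethane | ClC(Cl)(c1ccccc1)c1ccccc1 | starting material
3 | 2-(2,2-diphenyl-1,3-benzodioxol-5-yl)-5,7-dihydroxy-4H-chromen-4-one | O=c1cc(-c2ccc3OC(c4ccccc4)(c4ccccc4)Oc3c2)oc2cc(O)cc(O)c12 | intermediate
4 | dimethyl sulfate | COS(=O)(=O)OC | starting material
5 | 2-(2,2-diphenyl-1,3-benzodioxol-5-yl)-5,7-dimethoxy-4H-chromen-4-one | COc1cc(OC)c2c(=O)cc(-c3ccc4OC(c5ccccc5)(c5ccccc5)Oc4c3)oc2c1 | intermediate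
6 | N-bromosuccinimide | O=C1CCC(=O)N1Br | starting material
7 | 6,8-dibromo-2-(2,2-diphenyl-1,3-benzodioxol-5-yl)-5,7-dimethoxy-4H-chromen-4-one | COc1c(Br)c(OC)c2c(=O)cc(-c3ccc4OC(c5ccccc5)(c5ccccc5)Oc4c3)oc2c1Br | intermediate
8 | sodium methoxide | C[O-].[Na+] | starting material
9 | 2-(2,2-diphenyl-1,3-benzodioxol-5-yl)-5,6,7,8-tetramethoxy-4H-chromen-4-one | COc1c(OC)c(OC)c2c(=O)cc(-c3ccc4OC(c5ccccc5)(c5ccccc5)Oc4c3)oc2c1OC | intermediate
10 | boron trichloride | ClB(Cl)Cl | starting material
11 | dichloroboryl chelate, not isolated: 2-(2-chloro-1,3,2-benzodioxaborol-5-yl)-5-(dichloroboryloxy)-6,7,8-trimethoxy-4H-chromen-4-one, the C4 carbonyl oxygen being coordinated to the boron on O5 | COc1c(OC)c(OB(Cl)Cl)c2c(=O)cc(-c3ccc4OB(Cl)Oc4c3)oc2c1OC | intermediate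
12 | sideritiflavone, 2-(3,4-dihydroxyphenyl)-5-hydroxy-6,7,8-trimethoxy-4H-chromen-4-one | COc1c(OC)c(O)c2c(=O)cc(-c3ccc(O)c(O)c3)oc2c1OC | target

Total step count: 5
Longest linear sequence: 5 steps (1 → 3 → 5 → 7 → 9 → 12)

Steps most likely to fail

Step 4. The coupling may lose to reduction of a C–Br bond to C–H, or to conjugate addition of methoxide at C2 followed by opening of ring C. The fallback changes the substrate so that the exchange runs on a phenoxide; it sets out from 3 and comes back to the route at 12. Compound 3 would be methylated only at the more acidic 7-hydroxyl (Me2SO4, 1.1 equiv, K2CO3, acetone, rt) to give 2-(2,2-diphenyl-1,3-benzodioxol-5-yl)-5-hydroxy-7-methoxy-4H-chromen-4-one F1. Bromination with NBS (2.1 equiv, DMF, 0 °C) should then give 6,8-dibromo-2-(2,2-diphenyl-1,3-benzodioxol-5-yl)-5-hydroxy-7-methoxy-4H-chromen-4-one F2. The exchange (NaOMe, CuBr, DMF, 110 °C) would run on the sodium 5-phenoxide, a charged chromone that resists nucleophilic attack at C2, as ortho-bromophenols are known to do, and should give 2-(2,2-diphenyl-1,3-benzodioxol-5-yl)-5-hydroxy-6,7,8-trimethoxy-4H-chromen-4-one F3. Hydrolysis of the ketal (AcOH/H2O 4:1, reflux) then leads to 12, so the selective demethylation of step 5 is not needed on this path.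

Step 5. A second ring A methyl group may be lost (most likely the central 7-methoxy or the 6-methoxy next to the boron-bound O5), or the ketal may open only in part. The fallback separates the two cleavages and uses Brønsted acids only; it sets out from 9 and comes back at 12. Hydrolysis of the ketal (AcOH/H2O 4:1, reflux) should give 2-(3,4-dihydroxyphenyl)-5,6,7,8-tetramethoxy-4H-chromen-4-one F4. Prolonged heating with concentrated aqueous HCl in EtOH at reflux, the acid-mediated 5-O-demethylation known for polymethoxyflavones, should then remove only the methyl group beside the protonated C4 carbonyl and give 12.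

Step 3. Site control may be lost, with bromination straying to ring B or C3, or the second bromination may stop short. The fallback reverses the order of bromination and methylation; it sets out from 3 and comes back at 7. Compound 3, whose two free phenols make ring A far more nucleophilic than any other position, would be brominated with NBS (2.05 equiv, THF, 0 °C) to 6,8-dibromo-2-(2,2-diphenyl-1,3-benzodioxol-5-yl)-5,7-dihydroxy-4H-chromen-4-one F5. Methylation of both hydroxyls (Me2SO4, K2CO3, acetone, reflux) should then give 7.

Further compounds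
F1 | step 4 | 2-(2,2-diphenyl-1,3-benzodioxol-5-yl)-5-hydroxy-7-methoxy-4H-chromen-4-one | COc1cc(O)c2c(=O)cc(-c3ccc4OC(c5ccccc5)(c5ccccc5)Oc4c3)oc2c1
F2 | step 4 | 6,8-dibromo-2-(2,2-diphenyl-1,3-benzodioxol-5-yl)-5-hydroxy-7-methoxy-4H-chromen-4-one | COc1c(Br)c(O)c2c(=O)cc(-c3ccc4OC(c5ccccc5)(c5ccccc5)Oc4c3)oc2c1Br
F3 | step 4 | 2-(2,2-diphenyl-1,3-benzodioxol-5-yl)-5-hydroxy-6,7,8-trimethoxy-4H-chromen-4-one | COc1c(OC)c(O)c2c(=O)cc(-c3ccc4OC(c5ccccc5)(c5ccccc5)Oc4c3)oc2c1OC
F4 | step 5 | 2-(3,4-dihydroxyphenyl)-5,6,7,8-tetramethoxy-4H-chromen-4-one | COc1c(OC)c(OC)c2c(=O)cc(-c3ccc(O)c(O)c3)oc2c1OC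
F5 | step 3 | 6,8-dibromo-2-(2,2-diphenyl-1,3-benzodioxol-5-yl)-5,7-dihydroxy-4H-chromen-4-one | Oc1c(Br)c(O)c2c(=O)cc(-c3ccc4OC(c5ccccc5)(c5ccccc5)Oc4c3)oc2c1Br
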